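**Retrosynthetic overview**

1. 19 ⇐ 18 (hydrogenolysis of nine benzyl ethers) ⇐ 17 (one double asymmetric hydrogenation with dynamic kinetic resolution sets C2 and C3 of both flavan units) ⇐ 16 (unmasking of two dithioketals). Unit 1 is the catechol-type half (rings A, C, B); unit 2 is the pyrogallol-type half (phloroglucinol ring D, pyran ring F, pyrogallol ring E).
2. 16 ⇐ biaryl dialdehyde 14 + two molecules of ring A/D reagent 8: one operation makes O1–C8a and C2–C3 of pyran ring C and the same two bonds of pyran ring F (umpolung acyl-anion addition to the aldehyde, then SNAr ring closure).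
3. Enabling feature: in each heterocycle C2 is a benzylic, O1-bearing carbon on ring B (or E), a latent ArCH=O. C3 is a carbinol carbon between C2 and the C4 methylene, a latent carbonyl usable as an acyl anion. C8a of the phloroglucinol ring A (or D) lies ortho to C4a, so a C3–C4–C4a–C8a unit with fluoride at C8a can close onto the C2–O1 unit. Both chroman halves are identical, so one reagent builds both.
4. 14 ⇐ Suzuki–Miyaura union of rings B and E (boronate 11 + bromide 13); 8 ⇐ alkylation of silyl dithiane 6 with benzylic bromide 5 (from 5-fluororesorcinol 1).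
5. Order of ring formation: rings A/D, B and E are bought as benzenes; the B–E biaryl bond comes first, rings C and F close together in the key step, and the four stereocentres are set afterwards.

Key step: step 10

Remark on the chemistry: the SMILES defines the four carbon stereocentres (2R,3R in both units) but no sense for the hindered biaryl axis, so both axial isomers answer to it; the route sets the four centres, and the axial diastereomers of 18 are assumed separable by chromatography, the one matching the natural axis being carried on.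

**Route**

Step 1
Reactants: 1 5-fluorobenzene-1,3-diol
Product: 2 1,3-bis(benzyloxy)-5-fluorobenzene
Conditions: BnBr, K2CO3, DMF, 60 °C
Reagents that add atoms: benzyl bromide, BrCc1ccccc1
Why: Williamson ether synthesis on both phenols; benzyl is chosen because all nine aryl ethers of the route fall together in the final hydrogenolysis.

Step 2
Reactants: 2 1,3-bis(benzyloxy)-5-fluorobenzene
Product: 3 2,4-bis(benzyloxy)-6-fluorobenzaldehyde
Conditions: POCl3, DMF, 0 to 70 °C; then aq. NaOAc
Reagents that add atoms: N,N-dimethylformamide, CN(C)C=O; water, O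
Why: Vilsmeier–Haack formylation at the carbon para to one benzyloxy group and ortho to the other (next to F), the less crowded of the doubly activated sites; a minor isomer formylated between the two benzyloxy groups would be removed by crystallisation.

Step 3
Reactants: 3 2,4-bis(benzyloxy)-6-fluorobenzaldehyde
Product: 4 [2,4-bis(benzyloxy)-6-fluorophenyl]methanol
Conditions: NaBH4, THF/MeOH, 0 °C
Reagents that add atoms: none
Why: Borohydride reduction of an aromatic aldehyde to the benzylic alcohol, with no other reducible group present.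

Step 4
Reactants: 4 [2,4-bis(benzyloxy)-6-fluorophenyl]methanol
Product: 5 2,4-bis(benzyloxy)-6-fluorobenzyl bromide
Conditions: PBr3, CH2Cl2, −10 °C; used at once
Reagents that add atoms: phosphorus tribromide, BrP(Br)Br
Why: Alcohol-to-bromide conversion through the bromophosphite (SN2); the electron-rich benzylic bromide is labile and is therefore taken on cold without storage.

Step 5
Reactants: 6 2-(trimethylsilyl)-1,3-dithiane; 5 2,4-bis(benzyloxy)-6-fluorobenzyl bromide
Product: 8 2-[2,4-bis(benzyloxy)-6-fluorobenzyl]-2-(trimethylsilyl)-1,3-dithiane, via 2-lithio-2-(trimethylsilyl)-1,3-dithiane 7 (not isolated)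
Conditions: n-BuLi, THF, −30 °C; then 5, −78 to 0 °C
Reagents that add atoms: none
Why: Corey–Seebach alkylation of the lithiated silyl dithiane with a primary benzylic bromide; silicon is in place before the fluoroarene arrives, so butyllithium never meets the acidic ring C–H flanked by F and OBn.

Step 6
Reactants: 9 3,4-bis(benzyloxy)benzaldehyde
Product: 10 4,5-bis(benzyloxy)-2-bromobenzaldehyde
Conditions: Br2, NaOAc, AcOH, rt
Reagents that add atoms: bromine, BrBr
Why: Electrophilic aromatic bromination at the position para to the 3-benzyloxy group and ortho to the formyl group, the regiochemistry known for 3,4-dialkoxybenzaldehydes.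

Step 7
Reactants: 10 4,5-bis(benzyloxy)-2-bromobenzaldehyde
Product: 11 4,5-bis(benzyloxy)-2-(4,4,5,5-tetramethyl-1,3,2-dioxaborolan-2-yl)benzaldehyde
Conditions: B2pin2, Pd(dppf)Cl2 (cat.), KOAc, 1,4-dioxane, 90 °C
Reagents that add atoms: bis(pinacolato)diboron, CC1(C)OB(OC1(C)C)B1OC(C)(C)C(C)(C)O1
Why: Miyaura borylation of the aryl bromide; the weak acetate base leaves the aldehyde alone and does not promote biaryl homocoupling.

Step 8
Reactants: 12 3,4,5-tris(benzyloxy)benzaldehyde
Product: 13 3,4,5-tris(benzyloxy)-2-bromobenzaldehyde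
Conditions: NBS, MeCN, 40 °C, dark
Reagents that add atoms: N-bromosuccinimide, O=C1CCC(=O)N1Br
Why: Electrophilic aromatic bromination at one of the two equivalent positions ortho to the formyl group (ortho and para to benzyloxy groups); the first bromine deactivates the ring against a second.

Step 9
Reactants: 11 4,5-bis(benzyloxy)-2-(4,4,5,5-tetramethyl-1,3,2-dioxaborolan-2-yl)benzaldehyde; 13 3,4,5-tris(benzyloxy)-2-bromobenzaldehyde
Product: 14 4,4',5,5',6-pentakis(benzyloxy)biphenyl-2,2'-dicarbaldehyde
Conditions: Pd(OAc)2 (cat.), SPhos, K3PO4, toluene/H2O, 90 °C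
Reagents that add atoms: none
Why: Suzuki–Miyaura coupling with a dialkylbiarylphosphine ligand suited to tri-ortho-substituted biaryls; it joins rings B and E, and both formyl groups are tolerated.

Step 10
Reactants: 14 4,4',5,5',6-pentakis(benzyloxy)biphenyl-2,2'-dicarbaldehyde; 8 2-[2,4-bis(benzyloxy)-6-fluorobenzyl]-2-(trimethylsilyl)-1,3-dithiane (two molecules)
Product: 16 4,4',5,5',6-pentakis(benzyloxy)-2,2'-bis{5,7-bis(benzyloxy)spiro[chromane-3,2'-[1,3]dithian]-2-yl}biphenyl (bis-spirodithiane; mixture of stereoisomers), via bis-silyl-ether double adduct 15 (not isolated)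
Conditions: 8 (2.4 equiv), Bu4N[Ph3SiF2] (10 mol%), 4 Å MS, DMF, −20 °C to rt; then CsF (3 equiv), 90 °C
Reagents that add atoms: none
Why: Proposed new method: a fluoride-relay [4+2] annulation in which fluoride attacks silicon of 8 and releases the 2-dithianyl carbanion (C3 as a masked acyl anion), this adds to each formyl carbon of 14 (the C2–C3 bonds of rings C and F), and the benzylic oxide at O1, held as silyl ether 15 until both additions are complete and then freed by CsF, displaces the ortho fluoride at C8a of ring A (or D) through a Meisenheimer adduct (the O1–C8a bonds), the expelled fluoride re-entering the cycle so that Me3SiF is the only by-product. The closest known reactions are the Lewis-base-triggered 1,2-addition of 2-silyl-1,3-dithianes to aldehydes (Corey–Seebach umpolung) and the intramolecular SNAr etherification of non-activated aryl fluorides by alkoxides; their merger into one fluoride-turnover operation is the new element. Rings C and F each close by a 6-exo-trig addition–elimination at an aromatic carbon, helped by the gem-dithio substitution at C3 (Thorpe–Ingold effect). The two new stereocentres (C2 of each unit) form without control, which is accepted because both become epimerisable next to the C3 ketone and are set in step 12. The step needs chemoselectivity (carbon nucleophile on CHO, oxygen nucleophile on C–F, no hydride transfer or lactol trapping between the two ortho formyl groups) and a single mode of closure: silyl transfer caps each oxide during the addition stage, the carbanion is released only in the presence of aldehyde so the ring C–H flanked by F and OBn is left alone, the dithioketal leaves no second oxygen at C3 that could close a five-membered ring, and ring A offers one fluoride, meta to both benzyloxy groups, so only C8a is attacked.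

Step 11
Reactants: 16 bis-spirodithiane
Product: 17 4,4',5,5',6-pentakis(benzyloxy)-2,2'-bis[5,7-bis(benzyloxy)-3-oxochroman-2-yl]biphenyl (nona-O-benzyl bis(flavan-3-one); C2 epimers)
Conditions: MeI, CaCO3, MeCN/THF/H2O, 45 °C
Reagents that add atoms: water, O
Why: Alkylative hydrolysis of both dithioketals (S-methylation, then hydrolysis of the sulfonium) under near-neutral conditions that spare benzyl ethers and the base- and air-sensitive 2-arylchroman-3-ones; the C2 configuration is irrelevant at this stage.

Step 12
Reactants: 17 nona-O-benzyl bis(flavan-3-one)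
Product: 18 4,4',5,5',6-pentakis(benzyloxy)-2,2'-bis[(2R,3R)-5,7-bis(benzyloxy)-3-hydroxychroman-2-yl]biphenyl (nona-O-benzyl ether of the target)
Conditions: RuCl2[(S)-xylbinap][(S)-daipen] (cat.), KOt-Bu (cat.), H2 (20 atm), i-PrOH/THF, 30 °C
Reagents that add atoms: none
Why: Noyori-type asymmetric hydrogenation with dynamic kinetic resolution: C2 of each chroman-3-one (benzylic and alpha to both O1 and the carbonyl) epimerises through the enolate under catalytic base, the (S)-diphosphine/diamine ruthenium hydride reduces the (2R)-ketone faster and delivers hydride to the C3 face opposite the C2 aryl group, so each unit should emerge 2,3-cis with 2R,3R configuration (sense assigned by analogy with 2-alkoxy- and 2-alkylcyclohexanones), while benzyl ethers are inert to this catalyst.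

Step 13
Reactants: 18 nona-O-benzyl ether of the target
Product: 19 degalloyl theasinensin F
Conditions: H2 (1 atm), Pd(OH)2/C, THF/MeOH, rt
Reagents that add atoms: none
Why: Hydrogenolysis of the nine O-benzyl ethers under mild conditions that should leave the cyclic benzylic C2–O1 ethers and all four stereocentres untouched.

**Compound list**

1 | 5-fluorobenzene-1,3-diol (5-fluororesorcinol) | Oc1cc(O)cc(F)c1 | starting material
2 | 1,3-bis(benzyloxy)-5-fluorobenzene | Fc1cc(OCc2ccccc2)cc(OCc2ccccc2)c1 | intermediate
3 | 2,4-bis(benzyloxy)-6-fluorobenzaldehyde | O=Cc1c(F)cc(OCc2ccccc2)cc1OCc1ccccc1 | intermediate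
4 | [2,4-bis(benzyloxy)-6-fluorophenyl]methanol | OCc1c(F)cc(OCc2ccccc2)cc1OCc1ccccc1 | intermediate
5 | 2,4-bis(benzyloxy)-6-fluorobenzyl bromide | BrCc1c(F)cc(OCc2ccccc2)cc1OCc1ccccc1 | intermediate
6 | 2-(trimethylsilyl)-1,3-dithiane | C[Si](C)(C)C1SCCCS1 | starting material
7 | 2-lithio-2-(trimethylsilyl)-1,3-dithiane | [Li]C1([Si](C)(C)C)SCCCS1 | intermediate
8 | 2-[2,4-bis(benzyloxy)-6-fluorobenzyl]-2-(trimethylsilyl)-1,3-dithiane | C[Si](C)(C)C1(Cc2c(F)cc(OCc3ccccc3)cc2OCc2ccccc2)SCCCS1 | intermediate
9 | 3,4-bis(benzyloxy)benzaldehyde | O=Cc1ccc(OCc2ccccc2)c(OCc2ccccc2)c1 | starting material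
10 | 4,5-bis(benzyloxy)-2-bromobenzaldehyde | O=Cc1cc(OCc2ccccc2)c(OCc2ccccc2)cc1Br | intermediate
11 | 4,5-bis(benzyloxy)-2-(4,4,5,5-tetramethyl-1,3,2-dioxaborolan-2-yl)benzaldehyde | O=Cc1cc(OCc2ccccc2)c(OCc2ccccc2)cc1B1OC(C)(C)C(C)(C)O1 | intermediate
12 | 3,4,5-tris(benzyloxy)benzaldehyde | O=Cc1cc(OCc2ccccc2)c(OCc2ccccc2)c(OCc2ccccc2)c1 | starting material
13 | 3,4,5-tris(benzyloxy)-2-bromobenzaldehyde | O=Cc1cc(OCc2ccccc2)c(OCc2ccccc2)c(OCc2ccccc2)c1Br | intermediate
14 | 4,4',5,5',6-pentakis(benzyloxy)biphenyl-2,2'-dicarbaldehyde | O=Cc1cc(OCc2ccccc2)c(OCc2ccccc2)cc1-c1c(C=O)cc(OCc2ccccc2)c(OCc2ccccc2)c1OCc1ccccc1 | intermediate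
15 | double adduct of 14 with two molecules of 8: each former formyl carbon is CH(OSiMe3) bonded to C2 of a 2-[2,4-bis(benzyloxy)-6-fluorobenzyl]-1,3-dithiane (stereoisomer mixture) | C[Si](C)(C)OC(c1cc(OCc2ccccc2)c(OCc2ccccc2)cc1-c1c(C(O[Si](C)(C)C)C2(Cc3c(F)cc(OCc4ccccc4)cc3OCc3ccccc3)SCCCS2)cc(OCc2ccccc2)c(OCc2ccccc2)c1OCc1ccccc1)C1(Cc2c(F)cc(OCc3ccccc3)cc2OCc2ccccc2)SCCCS1 | intermediate
16 | 4,4',5,5',6-pentakis(benzyloxy)-2,2'-bis{5,7-bis(benzyloxy)spiro[chromane-3,2'-[1,3]dithian]-2-yl}biphenyl (stereoisomer mixture at both C2 and the axis) | C1(c2cc(OCc3ccccc3)c(OCc3ccccc3)cc2-c2c(C3Oc4cc(OCc5ccccc5)cc(OCc5ccccc5)c4CC35SCCCS5)cc(OCc3ccccc3)c(OCc3ccccc3)c2OCc2ccccc2)Oc2cc(OCc3ccccc3)cc(OCc3ccccc3)c2CC12SCCCS2 | intermediate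
17 | 4,4',5,5',6-pentakis(benzyloxy)-2,2'-bis[5,7-bis(benzyloxy)-3-oxochroman-2-yl]biphenyl (C2 epimers) | O=C1Cc2c(OCc3ccccc3)cc(OCc3ccccc3)cc2OC1c1cc(OCc2ccccc2)c(OCc2ccccc2)cc1-c1c(C2Oc3cc(OCc4ccccc4)cc(OCc4ccccc4)c3CC2=O)cc(OCc2ccccc2)c(OCc2ccccc2)c1OCc1ccccc1 | intermediate
18 | 4,4',5,5',6-pentakis(benzyloxy)-2,2'-bis[(2R,3R)-5,7-bis(benzyloxy)-3-hydroxychroman-2-yl]biphenyl | c1ccccc1COc1cc(OCc3ccccc3)c2c(c1)O[C@H](c1cc(OCc3ccccc3)c(OCc3ccccc3)cc1-c1c([C@H]3Oc4cc(OCc5ccccc5)cc(OCc5ccccc5)c4C[C@H]3O)cc(OCc3ccccc3)c(OCc3ccccc3)c1OCc1ccccc1)[C@H](O)C2 | intermediate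
19 | degalloyl theasinensin F: 2,2'-bis[(2R,3R)-3,5,7-trihydroxychroman-2-yl]biphenyl-4,4',5,5',6-pentol | Oc1cc(O)c2c(c1)O[C@H](c1cc(O)c(O)cc1-c1c([C@H]3Oc4cc(O)cc(O)c4C[C@H]3O)cc(O)c(O)c1O)[C@H](O)C2 | target

**Step count and risks**

Total step count: 13. Longest linear sequence: 9 steps (steps 1–5, then 10–13).

Steps most likely to fail:

Step 10 (proposed new method). Three processes may defeat it. Protodesilylation of 8 may outrun its addition to the hindered aldehydes. After the first addition, the neighbouring formyl group may be trapped as a cyclic silylated lactol. The SNAr closure with the cesium alkoxide may be too slow, so the adduct decomposes on heating. The fallback, in known chemistry, separates the two bond formations and sets out from 14 and 8. Addition of 8 to 14 under catalytic Bu4N[Ph3SiF2] at −20 °C, followed by K2CO3/MeOH work-up, should give the bis-carbinol F1, which is isolated. Both rings are then closed by a stoichiometric strong base (KH, 18-crown-6, DMF, 0 to 60 °C; classical alkoxide SNAr on the aryl fluoride). The route is rejoined at 16.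

Step 12. Epimerisation at C2 may be slower than reduction on the crowded biaryl, so the dynamic resolution stays incomplete. Catalyst control may be poor in one axial isomer, or enolate formation may stall the hydrogenation. The fallback sets out from 17 and uses substrate control followed by resolution. LiBH(s-Bu)3 in THF at −78 °C delivers hydride opposite the C2 aryl group and should give the all-cis bis-carbinol stereoisomer mixture F2 without absolute control. Esterification with (S)-2-methoxy-2-phenylacetic acid (DCC, DMAP, CH2Cl2) gives diastereomeric bis-esters, from which the (2R,3R)/(2R,3R) bis-ester F3 is separated by chromatography. Methanolysis (K2CO3, MeOH/THF) returns the route at 18.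

Step 11. Unmasking of the two neopentyl-type dithioketals may be incomplete, and the liberated ketones may enolise and oxidise in air over a long reaction time. The fallback sets out from 16 and activates sulfur by oxidation instead of alkylation. NaIO4 in aqueous MeOH/THF at 0 °C should give the bis(dithiane S-oxide) F4. This thioacetal S-oxide hydrolyses readily with dilute aqueous HCl in THF at rt, and the route is rejoined at 17.

**Further compounds**

F1 | step 10 | bis-carbinol: double adduct of 14 with two dithianyl units from 8, both hydroxyl groups free (stereoisomer mixture) | OC(c1cc(OCc2ccccc2)c(OCc2ccccc2)cc1-c1c(C(O)C2(Cc3c(F)cc(OCc4ccccc4)cc3OCc3ccccc3)SCCCS2)cc(OCc2ccccc2)c(OCc2ccccc2)c1OCc1ccccc1)C1(Cc2c(F)cc(OCc3ccccc3)cc2OCc2ccccc2)SCCCS1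
F2 | step 12 | 4,4',5,5',6-pentakis(benzyloxy)-2,2'-bis[2,3-cis-5,7-bis(benzyloxy)-3-hydroxychroman-2-yl]biphenyl (all-cis, mixture of stereoisomers without absolute control) | OC1Cc2c(OCc3ccccc3)cc(OCc3ccccc3)cc2OC1c1cc(OCc2ccccc2)c(OCc2ccccc2)cc1-c1c(C2Oc3cc(OCc4ccccc4)cc(OCc4ccccc4)c3CC2O)cc(OCc2ccccc2)c(OCc2ccccc2)c1OCc1ccccc1
F3 | step 12 | bis[(S)-2-methoxy-2-phenylacetate] of 18 | c1ccccc1COc1cc(OCc3ccccc3)c2c(c1)O[C@H](c1cc(OCc3ccccc3)c(OCc3ccccc3)cc1-c1c([C@H]3Oc4cc(OCc5ccccc5)cc(OCc5ccccc5)c4C[C@H]3OC(=O)[C@@H](OC)c3ccccc3)cc(OCc3ccccc3)c(OCc3ccccc3)c1OCc1ccccc1)[C@H](OC(=O)[C@@H](OC)c1ccccc1)C2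
F4 | step 11 | bis(dithiane S-oxide) of 16: one sulfur of each spiro-dithiane oxidised to the sulfoxide (stereoisomer mixture) | C1(c2cc(OCc3ccccc3)c(OCc3ccccc3)cc2-c2c(C3Oc4cc(OCc5ccccc5)cc(OCc5ccccc5)c4CC35S(=O)CCCS5)cc(OCc3ccccc3)c(OCc3ccccc3)c2OCc2ccccc2)Oc2cc(OCc3ccccc3)cc(OCc3ccccc3)c2CC12S(=O)CCCS2
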